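Dawn with 4.0 mM of free catalyst or noon with 1.2 mM: the quick answer on which finishes with the higher excess of left-handed product turns on one ratio.

| setting | Friday's | Saturday's | dawn | noon |
|---|---|---|---|---|
| left-handed substrate | 0.80 M | 0.80 M | 0.80 M | 0.80 M |
| right-handed substrate | 0.80 M | 0.80 M | 0.80 M | 0.80 M |
| reagent | 2.4 M | 2.4 M | 2.40 M | 2.40 M |
| free catalyst | 0.67 mM | 2.4 mM | 4.0 mM | 1.2 mM |
| racemization catalyst | 8 mM | 8 mM | 8.0 mM | 8.0 mM |
| impurity | 2.6 mM | 2.6 mM | 2.6 mM | 2.6 mM |
| remark | run made earlier | run made earlier |  |  |
| time |  |  | 10 h | 10 h |

| run | time / h | left-handed product / % | right-handed product / % | left-handed substrate / % |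
|---|---|---|---|---|
| Friday's | 0.667 | 6 | 2 | 47 |
| Friday's | 2.00 | 8 | 0 | 44 |
| Friday's | 3.00 | 8 | 0 | 43 |
| Friday's | 5.00 | 14 | 3 | 44 |
| Saturday's | 0.417 | 10 | 1 | 42 |
| Saturday's | 1.00 | 17 | 0 | 36 |
| Saturday's | 2.00 | 24 | 0 | 34 |
| Saturday's | 5.00 | 30 | 0 | 35 |

(each reading ± 1.5 percentage points)

1. which one finishes higher in excess of left-handed product over right-handed product in the product ("neither" within 2 percentage points) (dawn / noon / neither)
2. excess of left-handed product over right-handed product in the product at the end, dawn
3. excess of left-handed product over right-handed product in the product at the end, noon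

- free catalyst is single-handed; left-handed substrate and right-handed substrate are mirror images of each other, charged as a racemate, each of them at the stated concentration
- an excess is below zero if the other one leads

The symmetric case sets the zero. If free catalyst enters both product-forming rates, its concentration cancels in their ratio. With the two substrates level, left-handed over right-handed product then equals the selectivity factor s, and the excess is (s−1)/(s+1), zero at s = 1.

Saturday's readings at 5.00 h put the pair level: left-handed substrate 35 %, right-handed by balance 35.0 %. Their difference carries a scatter of 3.7 percentage points, however, so a smaller gap may remain. At 2.00 h the readings show a lag, with 42.0 % right-handed against 34 % left-handed.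

Summed over both runs, the readings give 117 % left-handed and 6.00 % right-handed product, so s reads 19.5. The pooled excess E, the excess of product from a level pair as read from these sums, is 90.2 %. The right-handed sum carries a scatter of 4.2 points, which spreads E from 83.9 % to 97.0 %.

Held through a whole run, the lag read at 2.00 h costs 2.2 points, less than the 6.3 points by which E spreads downward.

The forecast says dawn, with 95 % at dawn and 87 % at noon, since at noon “the same small right-handed amount dilutes it more”. This reckoning differs: E for both flasks, so neither.

The flask gives neither: dawn 97.3 %, noon 97.7 %, a gap of 0.40 points inside the margin of 2 points. Right-handed product ended at 0.598 % at dawn and 0.227 % at noon, falling along with left-handed product, 43.0 % and 19.5 %. One E served both flasks, and both stand above its 90.2 %, noon 0.70 points past the top of its spread.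

    reagent + free catalyst + left-handed substrate → free catalyst + left-handed product (k = 1.95 M⁻² min⁻¹)
    reagent + free catalyst + right-handed substrate → free catalyst + right-handed product (k = 0.0208 M⁻² min⁻¹)
    left-handed substrate + racemization catalyst ⇌ right-handed substrate + racemization catalyst, rate k3*[racemization catalyst]*[left-handed substrate] forward; the back reaction follows from the equilibrium constant (k = 1.02 M⁻¹ min⁻¹)
    2 reagent → homo dimer (k = 0.00481 M⁻¹ min⁻¹)
    racemization catalyst + impurity → spent catalyst (k = 933 M⁻¹ min⁻¹)
    free catalyst ⇌ dormant form (K = 10.6, k = 0.00174 min⁻¹)

For noon's neighbour with 3.00 mM of free catalyst, the charge cancels again, so E stays 90.2 % as for noon and the excess should match noon's. The computed excess is 97.4 %, with left-handed product at 36.6 % against noon's 19.5 %.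

All runs come from a simulation on assumed constants; the scatter is artificial.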